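At late times a flask that has stopped moving can be read without any rate constant, so this examination starts there.

the same everywhere: free catalyst 50 mM
- Sunday's: substrate 0.15 M; reagent 0.40 M; run made earlier
- Friday's: substrate 1.2 M; reagent 0.40 M; run made earlier
- north-west: substrate 0.12 M; reagent 0.400 M; time 20 d
- west: substrate 0.25 M; reagent 0.400 M; time 20 d
- south-east: substrate 0.50 M; reagent 0.400 M; time 20 d
- north-east: substrate 1.0 M; reagent 0.400 M; time 20 d

| run | time / d | product / % | substrate / % |
|---|---|---|---|
| Sunday's | 0.833 | 75 | 7 |
| Sunday's | 1.67 | 99 | 0 |
| Sunday's | 4.00 | 102 | 1 |
| Sunday's | 10.0 | 102 | 1 |
| Friday's | 0.833 | 16 | 83 |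
| Friday's | 1.67 | 26 | 68 |
| Friday's | 4.00 | 33 | 67 |
| Friday's | 10.0 | 32 | 68 |

(scatter of a reading: 1.5 percentage points)

- "hardly changes" means that all values lie within two and a half points (for a concentration: within two and a half percent of the largest)
- a step back or a flat step of under half a percent of the largest counts as no turn

- [product] at the end for north-west, west, south-east, north-east, in this order
- how the row runs (hardly changes / falls all the way / rises all the way / falls, then rises / rises, then falls)

*Has Friday's run stopped?* It seems so. Its product reads 33% at 4.00 d and 32% at 10.0 d, against a scatter of 1.5 percentage points.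

*What is that in molar?* I replace the flat end of the curve by its mean and multiply by the substrate charged, which gives 0.390 M. I call this reading the ceiling, P∞: the product at which a flask with this charge of reagent and catalyst stops while substrate is left over. Either reading alone would give 0.384 M or 0.396 M, so taking the mean costs little.

*What does the ceiling match?* It matches the reagent charge of 0.40 M, since the ratio is 0.975. That suggests one product per reagent.

*And a flask with less substrate than P∞?* Sunday's run, at 0.15 M, lies below the ceiling and ended at 102% of its charge. So I take the product to be the lower of the substrate charge and P∞.

*Here is the weak spot: are the new flasks finished in time?* Replace the rising curve by a straight line, with the mean rate r of Friday's first interval, 0.230 M d⁻¹. Filling the ceiling at r takes 1.70 d. The line is optimistic: Friday's first reading on the plateau stands at 4.00 d, a factor of 2.36 later. Even that is far shorter than the 20 d allowed.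

So my row is 0.12 M, 0.25 M, 0.390 M and 0.390 M. Its last step is flat, which counts as no turn, so the row rises all the way.

The forecast, which puts 0.12 M, 0.25 M, 0.4 M and 0.4 M and says the row rises all the way, uses the reagent charge where I use the ceiling: “So product = min(substrate, 0.40)”.

The flasks give 0.120 M, 0.250 M, 0.400 M and 0.400 M, and the row rises all the way.

    reagent + free catalyst → catalyst intermediate A (k = 20.3 M⁻¹ h⁻¹)
    catalyst intermediate A ⇌ catalyst intermediate B (K = 3.10, k = 12.5 h⁻¹)
    substrate + catalyst intermediate B → catalyst intermediate C (k = 11.7 M⁻¹ h⁻¹)
    catalyst intermediate C → catalyst intermediate D (k = 0.172 h⁻¹)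
    catalyst intermediate D → free catalyst + product (k = 36.7 h⁻¹)

The ceiling of 0.390 M, a reading, lies 0.0100 M below the product of south-east and north-east. Used on south-east, it leaves 22.0% of the substrate, and the flask shows 20.0%. On north-east it leaves 61.0%, and the flask shows 60.0%. In north-east the reagent is the limiting reagent, with 0% of it left at the end. Its falling level has a large effect there: with the reagent held at its charge, the product of north-east goes from 0.400 M to 1.00 M.

The numbers in the tables are calculated with constants of no real substance; scatter was added.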